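The cyclohexenone is cut at C5'–C6' and C1'–C2'. Because C8'H2–O on the quaternary C6' and side-chain carbon C5 on the C1' carbinol are cis, both fit into one cis-fused γ-lactone (C1' = α-carbon, C6' = β-carbon), and that ring is the β-methyl butenolide dienophile. One Diels–Alder reaction of its l-menthyl acetal, (5R)-5-menthyloxy-4-methylfuran-2(5H)-one, with (E)-2-triethylsilyloxypenta-1,3-diene closes the carbocycle, sets C6' anti to the menthyloxy group and delivers C4' as a silyl enol ether. The lactone then steers C1' hydroxylation and releases C5 (alkyne, then Stille dienoate) and the 8'-hydroxyl (enantiopure HMG half-ester) separately.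

Key step: step 4

Remark: abscisic acid numbering is used (ring C1'–C6'; C7' = methyl on C2'; C8' = oxymethylene and C9' = methyl on C6'; side chain C1–C5; glutaryl carbons C1''–C5''); by CIP analysis the target is (1'R,6'S,3''R), anti attack on the (5R) acetal 5 gives (6'S), and esterifying the free acid arm of the (S)-half-ester 21 gives (3''R); pig liver esterase is assumed to hydrolyse the pro-R ester group of 20.

Step 1
Reactants: 1 glyoxylic acid; 2 propanal
Product: 3 5-hydroxy-4-methylfuran-2(5H)-one (racemic)
Conditions: morpholine·HCl, dioxane–H2O, reflux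
Reagents that add atoms: none
Why: Amine-mediated aldol condensation of the propanal enamine with the glyoxylic aldehyde, then dehydration and ring closure of the (Z)-4-oxobut-2-enoic acid to its cyclic pseudo-acid, is a standard entry to this hydroxybutenolide; the acetal carbon is racemic and labile, so nothing stereochemical is at stake.

Step 2
Reactants: 3 5-hydroxy-4-methylfuran-2(5H)-one; 4 (−)-menthol
Product: 5 (5R)-5-(l-menthyloxy)-4-methylfuran-2(5H)-one
Conditions: TsOH (cat.), toluene, reflux, Dean–Stark; crystallise from hexane; liquors re-equilibrated with TsOH and recrystallised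
Reagents that add atoms: none
Why: Acid-catalysed acetalisation (pseudo-ester formation) with azeotropic water removal gives both acetal epimers, which interconvert under the acid, so crystallisation of the (5R) epimer with recycling of the liquors should funnel the material to one diastereomer.

Step 3
Reactants: 6 (E)-pent-3-en-2-one
Product: 8 (E)-2-(triethylsilyloxy)penta-1,3-diene, via lithium dienolate 7 (not isolated)
Conditions: LDA, THF, −78 °C; then Et3SiCl, −78 → 0 °C
Reagents that add atoms: chlorotriethylsilane, CC[Si](Cl)(CC)CC
Why: Kinetic α'-deprotonation of the methyl ketone gives the cross-conjugated lithium dienolate, and O-silylation (enol silylation) traps it as the 2-silyloxy diene with the (E)-C3=C4 geometry unchanged.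

Step 4
Reactants: 5 (5R)-5-(l-menthyloxy)-4-methylfuran-2(5H)-one; 8 (E)-2-(triethylsilyloxy)penta-1,3-diene
Product: 9 silyl enol ether cycloadduct (cis-fused lactone acetal)
Conditions: 8 (3 equiv), Et3N (trace), BHT, CH2Cl2, 1.3 GPa, 45 °C
Reagents that add atoms: none
Why: Both σ-bonds form in one pericyclic event ([4πs+2πs] Diels–Alder reaction of an electron-rich diene with an electron-poor alkene, bond formation at the diene CH2 terminus running ahead), the closest known reaction type being auxiliary-controlled cycloadditions of 5-menthyloxy-2(5H)-furanones with 2-silyloxy dienes. The six-membered carbocycle is closed by intermolecular [4+2] cycloaddition: diene C1, which has the largest HOMO coefficient because of the 2-silyloxy donor, joins the lactone β-carbon (C5'–C6') and the methyl-bearing C4 joins the α-carbon (C1'–C2'), the para preference of the 2-donor and the ortho preference of the 4-methyl pointing the same way. C6' is set by approach of the diene to the face opposite the menthyloxy group on the adjacent acetal carbon C8'; C1' follows from suprafacial addition to the ring alkene, which forces the cis ring fusion; C2' follows from the endo position of the lactone carbonyl, which puts the C7' methyl cis to it. Only the facial selectivity is needed for the target, because C2' later becomes trigonal and C1' is re-set under control of the lactone, and it is secured by the acetal substituent sitting directly beside the carbon that becomes quaternary. The β-methyl group makes the dienophile sluggish, so pressure (negative activation volume) is used instead of prolonged heating, with a trace of amine to protect the enol ether.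

Step 5
Reactants: 9 silyl enol ether cycloadduct
Product: 10 enone lactone acetal (C2'=C3'–C4'=O)
Conditions: Pd(OAc)2 (1.05 equiv), MeCN, 25 °C
Reagents that add atoms: none
Why: In this Saegusa–Ito oxidation Pd(II) turns the silyl enol ether into the C3'-palladated ketone and β-hydride elimination can only involve C2'–H (C5' lies on the other side of the carbonyl), so the C2'=C3' enone forms regiospecifically and the C2' stereocentre is erased on purpose.

Step 6
Reactants: 10 enone lactone acetal
Product: 11 4'-dioxolane ketal of the lactone acetal
Conditions: TMSOCH2CH2OTMS, TMSOTf (cat.), CH2Cl2, −78 → −20 °C; pyridine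
Reagents that add atoms: 1,2-bis(trimethylsilyloxy)ethane, C[Si](C)(C)OCCO[Si](C)(C)C
Why: Noyori ketalisation works on enones at low temperature without moving the double bond and masks C4' against borohydride, DIBAL-H and later conjugate attack by the free 8'-hydroxyl at C2'; an exchange at the acetal carbon C8' would be harmless because that group is removed in step 7.

Step 7
Reactants: 11 4'-dioxolane ketal of the lactone acetal
Product: 14 ketal lactone (C5=O and O–C8'H2 with C1'–H), via formyl acid 12 (not isolated), via hydroxy acid 13 (not isolated)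
Conditions: KOH, NaBH4, EtOH–H2O, 0 → 25 °C; then AcOH (pH 4–5), 25 °C
Reagents that add atoms: none
Why: This is the usual reductive removal of an alkoxy group from a lactone acetal (saponification, carbonyl reduction, lactonisation): hydroxide opens the pseudo-ester, the hemiacetal collapses to the non-enolisable C8' aldehyde with loss of menthol, borohydride reduces it, and the cis γ-hydroxy acid recloses on mild acidification without touching C6' or C1'.

Step 8
Reactants: 14 ketal lactone
Product: 16 1'-hydroxy ketal lactone, via potassium enolate 15 (not isolated)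
Conditions: KHMDS, THF, −78 °C; then 2-(phenylsulfonyl)-3-phenyloxaziridine, −78 → −40 °C; AcOH
Reagents that add atoms: 2-(phenylsulfonyl)-3-phenyloxaziridine, O=S(=O)(N1OC1c1ccccc1)c1ccccc1
Why: In this Davis oxidation (α-hydroxylation of an ester enolate by an N-sulfonyloxaziridine) the only carbonyl α-hydrogen is the allylic ring-fusion C1'–H, the dienolate is attacked at its α-carbon, and because the 5/6 fusion can only stay cis the oxygen enters on the convex face that carries the C9' methyl, setting C1' with OH cis to that methyl and C5 cis to C8'.

Step 9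
Reactants: 16 1'-hydroxy ketal lactone
Product: 17 C5 lactol (anomer mixture)
Conditions: DIBAL-H (2.4 equiv), CH2Cl2, −78 °C; Rochelle salt
Reagents that add atoms: none
Why: DIBAL-H half-reduction of a γ-lactone stops at the aluminium lactolate at −78 °C (one equivalent is consumed by the tertiary hydroxyl) and leaves ketal and alkene alone.

Step 10
Reactants: 17 C5 lactol
Product: 19 1'-ethynyl diol (C5≡C4 with free 1'-OH and 8'-OH), via hydroxy aldehyde 18 (not isolated)
Conditions: dimethyl (1-diazo-2-oxopropyl)phosphonate, K2CO3, MeOH, 0 → 25 °C
Reagents that add atoms: dimethyl (1-diazo-2-oxopropyl)phosphonate, CC(=O)C(=[N+]=[N-])P(=O)(OC)OC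
Why: In this Seyferth–Gilbert homologation with the Ohira–Bestmann reagent the lactol opens to the hydroxy aldehyde, which the diazomethylphosphonate anion made in the flask converts to the terminal alkyne through a vinylidene carbene 1,2-hydrogen shift, freeing the 8'-hydroxyl with no electrophilic alkene nearby.

Step 11
Reactants: 20 dimethyl 3-hydroxy-3-methylpentanedioate
Product: 21 (S)-3-hydroxy-5-methoxy-3-methyl-5-oxopentanoic acid
Conditions: pig liver esterase, phosphate buffer pH 7.5, 25 °C; acidic work-up
Reagents that add atoms: water, O
Why: Enzymatic desymmetrisation of the prochiral diester (esterase hydrolysis) distinguishes the enantiotopic ester arms and is expected to give the (S)-half-ester, which sets the glutaryl stereocentre, and it should stop at the mono-acid because the anion is a poor substrate.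

Step 12
Reactants: 19 1'-ethynyl diol; 21 (S)-3-hydroxy-5-methoxy-3-methyl-5-oxopentanoic acid
Product: 22 8'-O-glutaryl ester (5''-methyl ester) of the ethynyl carbinol
Conditions: EDC·HCl, DMAP, CH2Cl2, 0 → 25 °C
Reagents that add atoms: none
Why: In this Steglich esterification the carbodiimide/DMAP-activated acid acylates the primary 8'-hydroxyl while the two tertiary hydroxyls are too hindered to react, and using the free acid arm of (S)-21 gives the (3''R) centre of the target.

Step 13
Reactants: 22 8'-O-glutaryl ester of the ethynyl carbinol
Product: 23 (E)-vinylstannane (C5=C4–SnBu3)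
Conditions: Bu3SnH, PdCl2(PPh3)2 (2 mol%), THF, 0 °C
Reagents that add atoms: tributyltin hydride, CCCC[SnH](CCCC)CCCC
Why: Palladium-catalysed hydrostannation is a syn addition that places tin on the terminal carbon, away from the fully substituted C1', and so gives the (E)-vinylstannane with the C4=C5 geometry of the target.

Step 14
Reactants: 24 but-2-ynoic acid
Product: 25 (Z)-3-iodobut-2-enoic acid
Conditions: NaI, AcOH, 110 °C
Reagents that add atoms: sodium iodide, [Na+].[I-]
Why: Hydroiodination of an ynoic acid with iodide in acetic acid is a conjugate anti addition of HI and gives the (Z)-β-iodo acid under kinetic control.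

Step 15
Reactants: 23 (E)-vinylstannane; 25 (Z)-3-iodobut-2-enoic acid
Product: 26 (2Z,4E)-dienoic acid with 4'-ketal and 5''-methyl ester
Conditions: PdCl2(MeCN)2 (5 mol%), iPr2NEt, DMF, 25 °C, dark
Reagents that add atoms: none
Why: Stille cross-coupling retains the geometry of both sp2 partners, so the (E)-stannane and the (Z)-iodide give the (2Z,4E)-dienoic acid directly, and the amine keeps the acid as its carboxylate to avoid protodestannylation.

Step 16
Reactants: 26 (2Z,4E)-dienoic acid with 4'-ketal and 5''-methyl ester
Product: 28 CNP0183058.1 (target), via ketal diacid 27 (not isolated)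
Conditions: Me3SnOH, 1,2-dichloroethane, 70 °C; then 1 M HCl, THF, 25 °C
Reagents that add atoms: trimethyltin hydroxide, C[Sn](C)(C)O; water, O
Why: Trimethyltin hydroxide ester hydrolysis prefers methyl esters over esters of hindered alcohols, so the 5''-methyl ester should be cleaved while the 8'-O-acyl link stays, and the dilute acid that frees the acids from their stannyl esters then hydrolyses the allylic dioxolane (acetal hydrolysis) to the enone, by which time O8' is acylated and cannot add to C2'.

Compound list
1 | glyoxylic acid (used as monohydrate) | O=CC(=O)O | starting material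
2 | propanal | CCC=O | starting material
3 | 5-hydroxy-4-methylfuran-2(5H)-one, racemic pseudo-acid | CC1=CC(=O)OC1O | intermediate
4 | (−)-menthol, (1R,2S,5R)-2-isopropyl-5-methylcyclohexan-1-ol | CC(C)[C@@H]1CC[C@@H](C)C[C@H]1O | starting material
5 | (5R)-5-[(1R,2S,5R)-menthyloxy]-4-methylfuran-2(5H)-one | CC1=CC(=O)O[C@H]1O[C@@H]2C[C@H](C)CC[C@H]2C(C)C | intermediate
6 | (E)-pent-3-en-2-one | C/C=C/C(C)=O | starting material
7 | lithium (E)-penta-1,3-dien-2-olate (cross-conjugated kinetic enolate) | [Li+].[O-]C(=C)/C=C/C | intermediate
8 | (E)-2-(triethylsilyloxy)penta-1,3-diene | C=C(O[Si](CC)(CC)CC)/C=C/C | intermediate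
9 | cycloadduct: cis-fused 3-(l-menthyloxy)-3a,7-dimethyl-5-(triethylsilyloxy)-3a,4,7,7a-tetrahydro-2-benzofuran-1(3H)-one (1 = C5 carbonyl, 3 = C8', 3a = C6', 5 = C4', 7 = C2', 7a = C1'; 7-methyl cis to the lactone carbonyl; menthyloxy cis to 3a-methyl and 7a-H, trans to the carbocycle) | C[C@H]1C=C(O[Si](CC)(CC)CC)C[C@@]2(C)[C@H](O[C@@H]3C[C@H](C)CC[C@H]3C(C)C)OC(=O)[C@@H]12 | intermediate
10 | enone lactone acetal: cis-fused 3-(l-menthyloxy)-3a,7-dimethyl-3a,4-dihydro-2-benzofuran-1,5(3H,7aH)-dione | CC1=CC(=O)C[C@@]2(C)[C@H](O[C@@H]3C[C@H](C)CC[C@H]3C(C)C)OC(=O)[C@@H]12 | intermediate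
11 | 4'-(1,3-dioxolane) ketal of 10 | CC1=CC2(OCCO2)C[C@@]3(C)[C@H](O[C@@H]4C[C@H](C)CC[C@H]4C(C)C)OC(=O)[C@@H]13 | intermediate
12 | ring-opened formyl acid (C8' aldehyde and C5 carboxylic acid cis, 4'-ketal; potassium salt in the flask) | CC1=CC2(OCCO2)C[C@@](C)(C=O)[C@H]1C(=O)O | intermediate
13 | hydroxy acid (C8'H2OH and C5 carboxylic acid cis, 4'-ketal) | CC1=CC2(OCCO2)C[C@@](C)(CO)[C@H]1C(=O)O | intermediate
14 | ketal lactone: cis-fused γ-lactone with C5=O and O–C8'H2, C1'–H, C2'=C3', 4'-dioxolane | CC1=CC2(OCCO2)C[C@@]3(C)COC(=O)[C@@H]13 | intermediate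
15 | potassium dienolate of 14 (C5(O−)=C1'–C2'=C3') | CC1=CC2(OCCO2)C[C@@]3(C)COC([O-])=C13.[K+] | intermediate
16 | 1'-hydroxy ketal lactone (1'-OH cis to the C9' methyl, lactone cis-fused) | CC1=CC2(OCCO2)C[C@@]3(C)COC(=O)[C@@]13O | intermediate
17 | C5 lactol of 16 (anomer mixture) | CC1=CC2(OCCO2)C[C@@]3(C)COC(O)[C@@]13O | intermediate
18 | open hydroxy aldehyde form of 17 (C5 aldehyde, 1'-OH, 8'-OH) | CC1=CC2(OCCO2)C[C@@](C)(CO)[C@@]1(O)C=O | intermediate
19 | 1'-ethynyl-1'-hydroxy-8'-hydroxy 4'-ketal (C5≡C4 cis to C8'H2OH) | CC1=CC2(OCCO2)C[C@@](C)(CO)[C@@]1(O)C#C | intermediate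
20 | dimethyl 3-hydroxy-3-methylpentanedioate | COC(=O)CC(C)(O)CC(=O)OC | starting material
21 | (S)-3-hydroxy-5-methoxy-3-methyl-5-oxopentanoic acid | OC(=O)C[C@](C)(O)CC(=O)OC | intermediate
22 | 8'-O-[(3R)-3-hydroxy-5-methoxy-3-methyl-5-oxopentanoyl] ester of 19 | CC1=CC2(OCCO2)C[C@@](C)(COC(=O)C[C@](C)(O)CC(=O)OC)[C@@]1(O)C#C | intermediate
23 | (E)-2-(tributylstannyl)vinyl analogue of 22 (tin on C4) | CC1=CC2(OCCO2)C[C@@](C)(COC(=O)C[C@](C)(O)CC(=O)OC)[C@@]1(O)/C=C/[Sn](CCCC)(CCCC)CCCC | intermediate
24 | but-2-ynoic acid | CC#CC(=O)O | starting material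
25 | (Z)-3-iodobut-2-enoic acid | C/C(I)=C/C(=O)O | intermediate
26 | 4'-ketal 5''-methyl ester of the target (free (2Z,4E)-dienoic acid) | CC1=CC2(OCCO2)C[C@@](C)(COC(=O)C[C@](C)(O)CC(=O)OC)[C@@]1(O)/C=C/C(C)=C\C(=O)O | intermediate
27 | 4'-ketal of the target (diacid) | CC1=CC2(OCCO2)C[C@@](C)(COC(=O)C[C@](C)(O)CC(=O)O)[C@@]1(O)/C=C/C(C)=C\C(=O)O | intermediate
28 | CNP0183058.1, (2Z,4E)-5-[(1R,6S)-6-({[(3R)-4-carboxy-3-hydroxy-3-methylbutanoyl]oxy}methyl)-1-hydroxy-2,6-dimethyl-4-oxocyclohex-2-en-1-yl]-3-methylpenta-2,4-dienoic acid | CC1=CC(=O)C[C@@](C)(COC(=O)C[C@](C)(O)CC(=O)O)[C@@]1(O)/C=C/C(C)=C\C(=O)O | target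

Total step count: 16. Longest linear sequence: 13 steps (1, 2, 4, 5, 6, 7, 8, 9, 10, 12, 13, 15, 16).

Steps most likely to fail

Step 4. What may go wrong: the trisubstituted β-methyl alkene may react too slowly to form the quaternary centre, so that diene oligomerisation or loss of the enol ether outruns the cycloaddition, or the anti facial bias may erode under forcing. The fallback sets out from 5 and returns at 9; it lowers the LUMO of the dienophile with a traceless α-bromine. Addition of Br2 to 5 gives the 3,4-dibromo lactone F1, and Et3N eliminates HBr to the 3-bromo butenolide F2. This more electron-poor dienophile is combined with 8 in the same orientation to give the 1'-bromo cycloadduct F3. Bu3SnH/AIBN then removes the bromine by radical reduction, with hydrogen delivered so that the ring fusion stays cis, which gives 9 (a C2' epimer would merge at 10).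

Step 8. What may go wrong: deprotonation of the hindered ring-fusion C–H may be slow or incomplete, oxygen may be transferred to the γ-carbon C3' of the dienolate, or the enolate may add to the sulfonimine by-product. The fallback sets out from 14 and returns at 16; it replaces the kinetic strong-base enolate by a thermodynamic weak-base autoxidation. Dilute HCl in THF unmasks the enone lactone F4, in which C1'–H is both α to the lactone and γ to the enone. Cs2CO3, O2 and P(OEt)3 in DMSO form the dienolate reversibly, and oxygen adds at C1', the usual γ site for enone dienolates, to give the 1'-hydroperoxy enone lactone F5. The phosphite reduces this in the flask to the 1'-hydroxy enone lactone F6, with oxygen on the same convex face. Noyori ketalisation as in step 6 then gives 16.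

Step 16. What may go wrong: hydrolysis may occur at the wrong carbonyl of the glutarate, which loses the 8'-O-acyl link and lets the freed 8'-hydroxyl add to C2' once the enone is unmasked, or cleavage of the methyl ester may be incomplete. The fallback sets out from 26 and returns at 27; it replaces acyl–oxygen hydrolysis by alkyl–oxygen cleavage. LiI in refluxing ethyl acetate, under argon in the dark, removes the methyl group by SN2 attack at the methyl carbon, a pathway closed to the neopentyl-type C8'H2–O ester. This gives 27 as its lithium salt, and the dilute-acid ketal hydrolysis of step 16 follows unchanged. This fallback makes no new compound (F0).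

Further compounds
F1 | step 4 | (5R)-3,4-dibromo-5-(l-menthyloxy)-4-methyldihydrofuran-2(3H)-one (C3/C4 diastereomers) | CC1(Br)C(Br)C(=O)O[C@H]1O[C@@H]2C[C@H](C)CC[C@H]2C(C)C
F2 | step 4 | (5R)-3-bromo-5-(l-menthyloxy)-4-methylfuran-2(5H)-one | CC1=C(Br)C(=O)O[C@H]1O[C@@H]2C[C@H](C)CC[C@H]2C(C)C
F3 | step 4 | 1'-bromo cycloadduct (7a-bromo analogue of 9) | C[C@H]1C=C(O[Si](CC)(CC)CC)C[C@@]2(C)[C@H](O[C@@H]3C[C@H](C)CC[C@H]3C(C)C)OC(=O)[C@@]12Br
F4 | step 8 | enone lactone (4'-ketone, C1'–H, C5=O/O–C8'H2 lactone) | CC1=CC(=O)C[C@@]2(C)COC(=O)[C@@H]12
F5 | step 8 | 1'-hydroperoxy enone lactone | CC1=CC(=O)C[C@@]2(C)COC(=O)[C@@]12OO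
F6 | step 8 | 1'-hydroxy enone lactone | CC1=CC(=O)C[C@@]2(C)COC(=O)[C@@]12O
F0 | step 16 | none | none
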